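## Structural features

The target 20 is the diester of an unsymmetrical C10 diacid, (2E,6E)-2,6-dimethylocta-2,6-dienedioic acid, with two identical bicyclic amino alcohols; one ester is an α-methyl enoate and the other a β-methyl enoate, so the molecule has no symmetry element. Each alcohol part is a cis-fused octahydrocyclopenta[c]pyridine: ring A is the cyclopentane (C4a, C5, C6, C7, C7a) and ring B the N-methylpiperidine (C1, N2, C3, C4, C4a, C7a), joined through the C4a–C7a bond. Five stereocentres are contiguous (C4, C4a, C7a, C7, C6; 4S,4aR,6S,7R,7aS): H4, H4a and H7a are all cis, the C7 methyl is trans to C1, and the C6 oxygen lies cis to the C7 methyl on the convex face. The fragile points are the two trisubstituted E-enoates (conjugate acceptors that can isomerise or deconjugate under base), the secondary-alkyl ester links and the basic tertiary amines. The real difficulty is the stereochemistry of the bicycle: the cis fusion, the C4 methyl relative to C4a, and a C6 oxygen on the face from which a hydride prefers to attack a C6 ketone, so that reduction gives the opposite epimer. The key step uses the fact that C4a is both the neighbour of methyl-bearing C4 and, through C5, the β-carbon of a C6 carbonyl: with a C4a=C5 enone in ring A, a vinyl unit carried on N2 of the C7a side chain can add to C4a, forming the C4–C4a bond, closing ring B and fixing the cis fusion.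

## Logic of the disconnections

**20 to 14 and 19.** The two C6–O bonds are cut on the alkyl side, not the acyl side. These are the only links between three otherwise separate carbon skeletons, and cutting on the alkyl side lets the oxygen arrive with inversion. The gain is two identical amino alcohols 14 and one acyclic diacid 19. The demand is a double SN2 esterification at a secondary carbon next to a methyl-bearing carbon, so 14 must be the 6R epimer, and the step must neither eliminate nor isomerise the enoates.

**14 to 13.** The C6–H bond and the N-methyl C–H bonds are removed: the carbinol goes back to a ketone and N–CH3 to N–CO2CH3. One hydride reagent makes both changes, and nitrogen stays non-basic through all earlier steps. The gain is that no separate N-methylation or deprotection is needed. The demand is hydride delivery to C6 from the convex face, which places the oxygen trans to the C7 methyl.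

**13 to 12.** The C4–H bond and one methyl C–H bond are removed, so the C4 methyl becomes an exocyclic methylene. An sp2 C4 is what a vinyl halide cyclisation leaves behind, and the folded cis-bicycle has one open face. The gain is one stereocentre fewer. The demand is hydrogen addition from the side of H4a without migration of the double bond.

**12 to 11.** The C4–C4a bond is cut and ring B opens. It is the one C–C bond of ring B that ends at a stereocentre β to the C6 carbonyl, so it can be made by adding a C4 vinylmetal to a C4a=C5 enone, with the short tether from C7a forcing the cis fusion. The gain is a monocyclic cyclopentenone with two stereocentres. The demand is ring closure before reduction of the vinylmetal, and no erosion at C7a. In 11 nitrogen carries CO2CH3 and not CH3. A free tertiary amine beside an enone with an acidic γ-hydrogen (H7a) would promote epimerisation at C7a and elimination of the amine, would bind palladium, and would make C3–N an allylic amine bond at the hydrogenation stage. The carbamate avoids all of this and is the N-methyl group in latent form.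

**11 to 9 (through 10).** The C4a=C5 double bond is removed. The saturated ketone has no γ-labile centre and can carry the side chain through the alkylation chemistry. The gain is a simple 2,3-trans-disubstituted cyclopentanone. The demand is dehydrogenation on the CH2 side of the ketone only, under conditions that do not enolise the product toward C7a and use no palladium while the vinyl bromide is present.

**9 to 8, and 8 to 6 and 7.** The dioxolane is restored and the N–C3 bond is cut. An N–allyl bond is made by SN2 alkylation of the carbamate anion, which needs NaH and therefore a masked ketone. The gain is that 7 is commercial and 6 is simple. The demand is alkylation at the allylic bromide only, and a ketal hydrolysis that spares the carbamate and the vinyl bromide.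

**6 to 4 (through 5), and 4 to 3.** The N–CO2CH3 bond is cut, the amine is traced to a nitro group and the ketal to the ketone. Nitro is the form in which the C1–N unit enters, and ketalisation before reduction prevents amine–ketone condensation. The gain is the nitro ketone 3. The demand is that the amine is acylated as soon as it forms.

**3 to 1 and 2.** The C7a–C1 bond is cut. Conjugate addition makes this bond and sets C7a, and C7 follows by equilibration to the trans isomer. The gain is two commercial compounds. The demand is enantiofacial control on an α-substituted cyclic enone, the least secure point before the key step.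

**19 to 17 (through 18), 17 to 16, 16 to 15.** The carboxyl groups are traced to primary allylic alcohols and the C8–O bond to an allylic C–H bond. 15 already has the whole carbon chain and one E double bond. The gain is that no C–C bond has to be formed. The demand is E-selective allylic oxidation and no later E/Z isomerisation.

## Other disconnections considered

**Alternative 1:** The cut removes the C7–CH3 and C7a–C1 bonds, the two substituents of ring A. It leads back to (R)-4-[(tert-butyldimethylsilyl)oxy]cyclopent-2-en-1-one A1 and N-benzyl-N-methylmethaniminium trifluoroacetate A2. In the forward step Me2CuLi would add at the future C7 anti to the silyloxy group, and the enolate would be trapped at C7a by A2 (conjugate addition–Mannich sequence). The product would be (2S,3R,4R)-2-{[benzyl(methyl)amino]methyl}-4-[(tert-butyldimethylsilyl)oxy]-3-methylcyclopentan-1-one A3, with its carbonyl at C4a.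
- In favour: A1 is a commercial enantiopure compound, so no asymmetric catalysis is needed. This is better than the chosen plan, whose first step is its least secure.
- In favour: two C–C bonds and two stereocentres arise in one operation, against one of each in step 7, and the C6 oxygen is already in place with a defined configuration, so no ketone reduction has to be face-selective. Both points are better than in the chosen plan.
- Against: A3 is a β-amino ketone that can lose the amine by retro-Mannich reaction or elimination, and the enolates on the way can expel the β-silyloxy group.
- Against: ring B does not yet exist. The benzyl group must be exchanged for the C3–C4 unit and the C4–C4a bond made at a ketone carbon, so C4a and C4 would both be set afterwards by reduction instead of by the geometry of a ring closure.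
- Equal: C6 is epimeric and needs the same final inversion as in the chosen route.
- Comparison: structurally this plan solves ring A and leaves ring B, the reverse of the chosen plan. Its stereocontrol is at least as reliable mechanistically. It should need more steps after its key step than the three that follow step 7.

**Alternative 2:** The cut removes C4a–C7a, C5–C6 and C6–C7, dissolving both rings. It leads back to methyl [(2E)-but-2-en-1-yl][(2S)-2-methylbut-3-yn-1-yl]carbamate A4 and carbon monoxide. Co2(CO)8 would complex the terminal alkyne, and the (E)-alkene and CO would insert (Pauson–Khand reaction). The product would be methyl (4S,7R,7aR)-4,7-dimethyl-6-oxo-1,3,4,6,7,7a-hexahydro-2H-cyclopenta[c]pyridine-2-carboxylate A5.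
- In favour: three C–C bonds and both rings form in one step, the best bond economy of all plans and better than the chosen one.
- In favour: C4 comes from a small chiral building block, so the facial question of step 8 does not arise (better), and the alkene geometry is transferred to the trans C7/C7a relationship.
- Equal: A5 carries the same carbamate and C6 carbonyl as 13, so the endgame would be shared.
- Against: the tether closes a six-membered ring (a 1,7-enyne) and the alkene is internal; both are known to lower Pauson–Khand efficiency.
- Against: C7a is controlled only by a remote 1,3-relationship to the C4 methyl across a flexible tether, and C4a would be set by hydrogenating the C4a=C5 bond of A5 and not by a tether that reaches one face only. Stoichiometric Co2(CO)8 is usual.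
- Comparison: the step count is better on paper and the structural simplification is the largest, but stereocontrol at C7a and C4a is weaker than in the chosen plan.

**Alternative 3:** The cut removes the C7–C7a bond of ring A. It leads back to methyl (3S,4R)-3-methyl-4-{(2Z)-2-[(trimethylsilyl)oxy]but-2-en-1-yl}-3,4-dihydropyridine-1(2H)-carboxylate A6. Anodic oxidation in methanol would join the enol ether carbon C7 to the enecarbamate carbon C7a, and methanol would capture the N-acyliminium ion at C1. The product would be methyl (4S,4aR,7R,7aS)-1-methoxy-4,7-dimethyl-6-oxooctahydro-2H-cyclopenta[c]pyridine-2-carboxylate A7 (C1 undefined).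
- In favour: two nucleophilic carbons are joined with electricity as the only oxidant, which is cleaner in reagent terms than the palladium/formate system of step 7 (better on this point), and the bond between two adjacent stereocentres is made directly.
- Equal: A7 differs from 13 only by the C1 methoxy group, so the endgame is shared. C7 stays epimerisable to trans, as in the chosen route.
- Against: A6 must already hold ring B with C4 and C4a cis on a tetrahydropyridine, and needs a regiodefined silyl enol ether of a ketone flanked by two methylene groups.
- Against: the cis fusion is expected but not geometrically enforced, the C1 methoxy group costs an extra reductive step (for example Et3SiH with BF3·OEt2), and electrochemical equipment is required.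
- Comparison: the hard stereochemistry (C4/C4a) is moved into a precursor that is longer to make, so the overall step count is expected to be higher than in the chosen plan, and stereocontrol in the ring closure is less certain.

Key step: step 7

**Assumptions and remarks.**
- Which pseudoenantiomeric cinchona amine (quinine- or quinidine-derived) gives the 3S adduct in step 1 is not predicted here. The step is written with the quinine-derived catalyst; the other is to be used if the sense of induction requires it.
- Geranyl acetate 15 is taken as the commercial C10 terpene, so the allylic oxidation needs no protection step.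
- The trans enone 11 and the cis-fused ketone 12 carry C7, C7a and C4a exactly as 20 requires. The only change made to the cyclisation substrate is the group on nitrogen.

## Route

Step 1
Reactants: 1 2-methylcyclopent-2-en-1-one; 2 nitromethane
Product: 3 (2R,3S)-2-methyl-3-(nitromethyl)cyclopentan-1-one
Conditions: 2 (10 equiv), 9-amino-9-deoxy-epi-quinine (20 mol%), PhCO2H (40 mol%), THF, 40 °C
Reagents that add atoms: none
Why: Proposed new method: the primary amine of the catalyst should condense with the hindered α-methyl enone to an iminium ion (a primary amine avoids the allylic strain that stops secondary amines here), the nitronate held by the protonated quinuclidine adds to one face of C3, and the enamine is protonated at C2 and hydrolysed, after which C2 equilibrates through the enamine to the trans isomer; the closest known reaction type is the primary-amine iminium-catalysed Michael addition of nitroalkanes to α-unsubstituted cycloalkenones, together with additions of other nucleophiles to α-branched enones under the same catalysis.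

Step 2
Reactants: 3 (2R,3S)-2-methyl-3-(nitromethyl)cyclopentan-1-one
Product: 4 (6R,7S)-6-methyl-7-(nitromethyl)-1,4-dioxaspiro[4.4]nonane
Conditions: HOCH2CH2OH, p-TsOH·H2O (cat.), PhMe, reflux (Dean–Stark)
Reagents that add atoms: ethylene glycol, OCCO
Why: Acid-catalysed acetalisation with azeotropic removal of water masks the ketone before amine formation and NaH chemistry; the nitro group and the β-stereocentre are inert, and the α-methyl centre can only relax toward the trans arrangement (it is re-equilibrated when the ketone is released in step 5).

Step 3
Reactants: 4 (6R,7S)-6-methyl-7-(nitromethyl)-1,4-dioxaspiro[4.4]nonane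
Product: 6 methyl {[(6R,7S)-6-methyl-1,4-dioxaspiro[4.4]nonan-7-yl]methyl}carbamate, via primary amine 5 (not isolated)
Conditions: H2 (3 atm), 10% Pd/C, MeOH, rt; filter; ClCO2Me, NaHCO3, CH2Cl2/H2O, 0 °C
Reagents that add atoms: methyl chloroformate, COC(=O)Cl
Why: Catalytic hydrogenation of the primary nitroalkane gives the amine, which is trapped at once by Schotten–Baumann acylation; the methyl carbamate is the latent N-methyl group and provides an N–H acidic enough for the next alkylation, and no stereocentre is touched.

Step 4
Reactants: 6 methyl {[(6R,7S)-6-methyl-1,4-dioxaspiro[4.4]nonan-7-yl]methyl}carbamate; 7 2,3-dibromoprop-1-ene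
Product: 8 methyl (2-bromoprop-2-en-1-yl){[(6R,7S)-6-methyl-1,4-dioxaspiro[4.4]nonan-7-yl]methyl}carbamate
Conditions: NaH, DMF, 0 °C; 7, 0 °C → rt
Reagents that add atoms: none
Why: N-Alkylation of the carbamate sodium salt by SN2 displacement of the allylic bromide of 7; the vinylic bromide does not react by SN2 and the ketal keeps ketone enolate chemistry out of the step.

Step 5
Reactants: 8 methyl (2-bromoprop-2-en-1-yl){[(6R,7S)-6-methyl-1,4-dioxaspiro[4.4]nonan-7-yl]methyl}carbamate
Product: 9 methyl (2-bromoprop-2-en-1-yl){[(1S,2R)-2-methyl-3-oxocyclopentyl]methyl}carbamate
Conditions: 1 M HCl, THF, rt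
Reagents that add atoms: water, O
Why: Acid hydrolysis of the dioxolane; the methyl carbamate and the vinyl bromide tolerate dilute acid, and the enolisable methyl-bearing carbon settles as the trans epimer under these conditions.

Step 6
Reactants: 9 methyl (2-bromoprop-2-en-1-yl){[(1S,2R)-2-methyl-3-oxocyclopentyl]methyl}carbamate
Product: 11 methyl (2-bromoprop-2-en-1-yl){[(1S,5R)-5-methyl-4-oxocyclopent-2-en-1-yl]methyl}carbamate, via trimethylsilyl enol ether 10 (not isolated)
Conditions: LiN(i-Pr)2 (commercial solution), Me3SiCl, THF, −78 °C; evaporate, pentane, filter; IBX (2-iodoxybenzoic acid), 4-methoxypyridine N-oxide, DMSO, rt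
Reagents that add atoms: chlorotrimethylsilane, C[Si](C)(C)Cl (its silyl group is carried by 10 only and is lost again in the oxidation)
Why: Kinetic deprotonation with in situ silylation places the enol ether on the CH2 side, away from the methyl-bearing α-carbon, and pentavalent-iodine oxidation of the silyl enol ether (the metal-free counterpart of a Saegusa–Ito oxidation) gives the enone under near-neutral conditions that spare the γ-stereocentre (ring C1, the future C7a); a palladium oxidant is avoided because zerovalent palladium formed from it would attack the vinyl bromide too early.

Step 7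
Reactants: 11 methyl (2-bromoprop-2-en-1-yl){[(1S,5R)-5-methyl-4-oxocyclopent-2-en-1-yl]methyl}carbamate
Product: 12 methyl (4aS,7R,7aS)-7-methyl-4-methylidene-6-oxooctahydro-2H-cyclopenta[c]pyridine-2-carboxylate
Conditions: Pd(OAc)2 (10 mol%), PPh3 (20 mol%), HCO2Na, Bu4NCl, DMF, 80 °C
Reagents that add atoms: none
Why: Zerovalent palladium, formed in the flask from Pd(OAc)2 and PPh3, inserts into the C–Br bond to give a vinylpalladium bromide. Intramolecular syn carbopalladation of the enone then places the vinyl carbon on the β-carbon C4a and palladium on C5, closing ring B in the 6-exo-trig mode; the 7-endo path is disfavoured by ring size and by the polarisation of the enone. The palladium enolate has its only β-hydrogen (H4a) anti to the metal, so β-hydride elimination cannot occur; formate delivers hydride with loss of CO2 and reductive elimination returns zerovalent palladium, which is the known intramolecular reductive Heck (conjugate) cyclisation of vinyl halides onto cyclic enones. The new stereocentre C4a is controlled by C7a: the three-atom tether can reach C4a only from the face on which it is attached, so the fusion must be cis. The selectivity needed is ring closure ahead of direct formate reduction of the vinylpalladium, which the short tether and the unhindered disubstituted enone should secure. C7 is epimerisable but trans to C1 is the favoured arrangement, and the carbamate nitrogen can neither ligate palladium nor act as a base toward H7a.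

Step 8
Reactants: 12 methyl (4aS,7R,7aS)-7-methyl-4-methylidene-6-oxooctahydro-2H-cyclopenta[c]pyridine-2-carboxylate
Product: 13 methyl (4S,4aR,7R,7aS)-4,7-dimethyl-6-oxooctahydro-2H-cyclopenta[c]pyridine-2-carboxylate
Conditions: H2 (1 atm), PtO2, EtOAc, rt
Reagents that add atoms: none
Why: Heterogeneous syn-hydrogenation of the 1,1-disubstituted alkene; in either chair of ring B the face of C4 on the side of C5 and C7 is covered by ring A, so hydrogen should arrive on the face that carries H4a and the methyl ends cis to C5 (4S); PtO2 is chosen over a palladium catalyst to limit migration of the double bond toward nitrogen.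

Step 9
Reactants: 13 methyl (4S,4aR,7R,7aS)-4,7-dimethyl-6-oxooctahydro-2H-cyclopenta[c]pyridine-2-carboxylate
Product: 14 (4S,4aR,6R,7R,7aS)-2,4,7-trimethyloctahydro-1H-cyclopenta[c]pyridin-6-ol
Conditions: LiAlH4, THF, 0 °C; then reflux; aq. NaOH work-up
Reagents that add atoms: none
Why: LiAlH4 reduces the ketone first, with hydride expected on the convex face (the concave face is screened by ring B, and small hydrides add to 2-alkylcyclopentanones syn to the alkyl group), which gives the 6R alcohol trans to the C7 methyl; at reflux the same reagent reduces the methyl carbamate to the N-methyl amine.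

Step 10
Reactants: 15 geranyl acetate
Product: 16 (2E,6E)-8-hydroxy-3,7-dimethylocta-2,6-dien-1-yl acetate
Conditions: SeO2 (cat.), t-BuOOH, salicylic acid (cat.), CH2Cl2, rt
Reagents that add atoms: selenium dioxide, O=[Se]=O; tert-butyl hydroperoxide, CC(C)(C)OO
Why: Catalytic SeO2 allylic oxidation (ene reaction followed by a [2,3]-sigmatropic shift) is selective for the (E)-methyl of the terminal trisubstituted alkene while the acetate shields the other allylic terminus; over-oxidation at C8 would be harmless because that carbon is oxidised further in step 12.

Step 11
Reactants: 16 (2E,6E)-8-hydroxy-3,7-dimethylocta-2,6-dien-1-yl acetate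
Product: 17 (2E,6E)-2,6-dimethylocta-2,6-diene-1,8-diol
Conditions: K2CO3, MeOH, rt
Reagents that add atoms: none
Why: Base-catalysed transesterification removes the acetate without touching either alkene.

Step 12
Reactants: 17 (2E,6E)-2,6-dimethylocta-2,6-diene-1,8-diol
Product: 19 (2E,6E)-2,6-dimethylocta-2,6-dienedioic acid, via dialdehyde 18 (not isolated)
Conditions: TEMPO (2,2,6,6-tetramethylpiperidin-1-oxyl, cat.), PhI(OAc)2, CH2Cl2, rt; then NaClO2, NaH2PO4, 2-methylbut-2-ene, t-BuOH/H2O, rt
Reagents that add atoms: sodium chlorite, [Na+].[O-]Cl=O
Why: Oxoammonium oxidation takes both allylic alcohols to the dienedial without disturbing alkene geometry, and buffered chlorite with an alkene scavenger (Pinnick oxidation) converts both enals to the acids; neither stage is acidic or basic enough to isomerise the 2E or 6E bond.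

Step 13
Reactants: 14 (4S,4aR,6R,7R,7aS)-2,4,7-trimethyloctahydro-1H-cyclopenta[c]pyridin-6-ol; 19 (2E,6E)-2,6-dimethylocta-2,6-dienedioic acid
Product: 20 bis[(4S,4aR,6S,7R,7aS)-2,4,7-trimethyloctahydro-1H-cyclopenta[c]pyridin-6-yl] (2E,6E)-2,6-dimethylocta-2,6-dienedioate
Conditions: 14 (2.2 equiv), PPh3, DIAD (diisopropyl azodicarboxylate), THF, 0 °C → rt
Reagents that add atoms: none
Why: Double Mitsunobu esterification: each C6 alkoxyphosphonium ion is displaced by a carboxylate of 19 from the open convex face with SN2 inversion (6R to 6S), which is why the 6R alcohol was prepared; the enoic acids are acidic enough to protonate the betaine, ring B sits on the face of the leaving group so nitrogen cannot participate, and the mild neutral conditions leave both E-enoates intact.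

## Compound list

1 | 2-methylcyclopent-2-en-1-one | CC1=CCCC1=O | starting material
2 | nitromethane | C[N+](=O)[O-] | starting material
3 | (2R,3S)-2-methyl-3-(nitromethyl)cyclopentan-1-one | O=C1CC[C@H](C[N+](=O)[O-])[C@H]1C | intermediate
4 | (6R,7S)-6-methyl-7-(nitromethyl)-1,4-dioxaspiro[4.4]nonane | C12(OCCO1)CC[C@H](C[N+](=O)[O-])[C@H]2C | intermediate
5 | [(6R,7S)-6-methyl-1,4-dioxaspiro[4.4]nonan-7-yl]methanamine | C12(OCCO1)CC[C@H](CN)[C@H]2C | intermediate
6 | methyl {[(6R,7S)-6-methyl-1,4-dioxaspiro[4.4]nonan-7-yl]methyl}carbamate | C12(OCCO1)CC[C@H](CNC(=O)OC)[C@H]2C | intermediate
7 | 2,3-dibromoprop-1-ene | C=C(Br)CBr | starting material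
8 | methyl (2-bromoprop-2-en-1-yl){[(6R,7S)-6-methyl-1,4-dioxaspiro[4.4]nonan-7-yl]methyl}carbamate | C12(OCCO1)CC[C@H](CN(C(=O)OC)CC(Br)=C)[C@H]2C | intermediate
9 | methyl (2-bromoprop-2-en-1-yl){[(1S,2R)-2-methyl-3-oxocyclopentyl]methyl}carbamate | O=C1CC[C@H](CN(C(=O)OC)CC(Br)=C)[C@H]1C | intermediate
10 | methyl (2-bromoprop-2-en-1-yl){[(1S,5R)-5-methyl-4-[(trimethylsilyl)oxy]cyclopent-3-en-1-yl]methyl}carbamate | C[Si](C)(C)OC1=CC[C@H](CN(C(=O)OC)CC(Br)=C)[C@H]1C | intermediate
11 | methyl (2-bromoprop-2-en-1-yl){[(1S,5R)-5-methyl-4-oxocyclopent-2-en-1-yl]methyl}carbamate | O=C1C=C[C@H](CN(C(=O)OC)CC(Br)=C)[C@H]1C | intermediate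
12 | methyl (4aS,7R,7aS)-7-methyl-4-methylidene-6-oxooctahydro-2H-cyclopenta[c]pyridine-2-carboxylate | O=C1C[C@H]2[C@H](CN(C(=O)OC)CC2=C)[C@H]1C | intermediate
13 | methyl (4S,4aR,7R,7aS)-4,7-dimethyl-6-oxooctahydro-2H-cyclopenta[c]pyridine-2-carboxylate | O=C1C[C@H]2[C@H](CN(C(=O)OC)C[C@H]2C)[C@H]1C | intermediate
14 | (4S,4aR,6R,7R,7aS)-2,4,7-trimethyloctahydro-1H-cyclopenta[c]pyridin-6-ol | O[C@@H]1C[C@H]2[C@H](CN(C)C[C@H]2C)[C@H]1C | intermediate
15 | geranyl acetate, (2E)-3,7-dimethylocta-2,6-dien-1-yl acetate | CC(C)=CCC/C(C)=C/COC(C)=O | starting material
16 | (2E,6E)-8-hydroxy-3,7-dimethylocta-2,6-dien-1-yl acetate | OC/C(C)=C/CC/C(C)=C/COC(C)=O | intermediate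
17 | (2E,6E)-2,6-dimethylocta-2,6-diene-1,8-diol | OC/C(C)=C/CC/C(C)=C/CO | intermediate
18 | (2E,6E)-2,6-dimethylocta-2,6-dienedial | O=C/C(C)=C/CC/C(C)=C/C=O | intermediate
19 | (2E,6E)-2,6-dimethylocta-2,6-dienedioic acid | OC(=O)/C(C)=C/CC/C(C)=C/C(=O)O | intermediate
20 | bis[(4S,4aR,6S,7R,7aS)-2,4,7-trimethyloctahydro-1H-cyclopenta[c]pyridin-6-yl] (2E,6E)-2,6-dimethylocta-2,6-dienedioate | C/C(=C\C(=O)O[C@H]1C[C@H]2[C@H](CN(C)C[C@H]2C)[C@H]1C)CC/C=C(\C)C(=O)O[C@H]1C[C@H]2[C@H](CN(C)C[C@H]2C)[C@H]1C | target

## Step count and least certain steps

Total: 13 steps. Longest linear sequence: 10 steps (steps 1–9 and 13); steps 10–12 form the three-step diacid branch.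

**Step 1 (asymmetric Michael addition).** The most likely failure is slow iminium formation with the α-methyl enone and weak facial discrimination, because the α-substituent twists the iminium ion and the addition may then run largely through an uncatalysed general-base path. The fallback uses known chemistry, sets out from 1 and 2 and returns at 5. DBU-catalysed addition of 2 to 1 in MeCN gives the trans adduct as the racemate, that is 3 together with (2S,3R)-2-methyl-3-(nitromethyl)cyclopentan-1-one F1. Ketalisation as in step 2 gives 4 with (6S,7R)-6-methyl-7-(nitromethyl)-1,4-dioxaspiro[4.4]nonane F2. Hydrogenation as in the first half of step 3 gives 5 with [(6S,7R)-6-methyl-1,4-dioxaspiro[4.4]nonan-7-yl]methanamine F3. The amine is resolved by crystallisation from i-PrOH with mandelic acid (one enantiomer, whichever gives the less soluble salt with 5) as [(6R,7S)-6-methyl-1,4-dioxaspiro[4.4]nonan-7-yl]methanaminium mandelate F4. Aqueous NaOH releases 5, which is acylated as in step 3.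

**Step 7 (key step).** The most likely failure is formate reduction of the vinylpalladium intermediate before it cyclises (loss of bromine without ring closure), or base-induced dienolisation of the enone on heating with erosion at C7a. The fallback sets out from 11 and returns at 12: stoichiometric zerovalent nickel, Ni(cod)2 with Et3N in MeCN at rt. The vinylnickel species formed by insertion into the C–Br bond adds to C4a in conjugate fashion and the nickel enolate is protonated on work-up, so no hydride donor can intercept the vinyl–metal bond and no heating is needed. No new compound is made (F0).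

**Step 6 (enone formation).** The most likely failure is γ-deprotonation of the new enone (erosion of the future C7a centre or migration of the double bond), or hydrolysis of the silyl enol ether back to 9 in DMSO. The fallback sets out from 9 and returns at 11. The kinetic lithium enolate is trapped with PhSeCl at −78 °C as methyl (2-bromoprop-2-en-1-yl){[(1S,2R)-2-methyl-3-oxo-4-(phenylselanyl)cyclopentyl]methyl}carbamate F5. Oxidation with H2O2 and pyridine in CH2Cl2 at 0 °C then gives the selenoxide, which undergoes syn-elimination across the neighbouring CH2 within minutes under buffered conditions.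

**Step 8 (hydrogenation).** The most likely failure is migration of the exocyclic double bond into the ring toward nitrogen on the metal surface before reduction, or insufficient facial discrimination. The fallback sets out from 12 and returns at 13: hydrogen-atom-transfer hydrogenation with Mn(dpm)3 (cat.), PhSiH3 and t-BuOOH in i-PrOH at rt. A metal hydride gives a hydrogen atom to the terminal CH2, and the tertiary C4 radical takes its second hydrogen on the open face that carries H4a; this radical path has no surface-bound alkyl or allyl species that could move the double bond. No new compound is made (F0).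

**Step 9 (double reduction).** The most likely failure is incomplete facial selectivity at the C6 ketone, which in a one-pot double reduction would leave polar amino alcohol epimers that are hard to separate. The fallback sets out from 13 and returns at 14. Only the ketone is reduced, with NaBH4 in MeOH at −40 °C, to methyl (4S,4aR,6R,7R,7aS)-6-hydroxy-4,7-dimethyloctahydro-2H-cyclopenta[c]pyridine-2-carboxylate F6. If the C6 ratio is unsatisfactory, the neutral alcohol is equilibrated toward this trans (6R) epimer under Meerwein–Ponndorf–Verley conditions (Al(Oi-Pr)3, i-PrOH, trace acetone) or purified by chromatography. LiAlH4 in refluxing THF then converts the carbamate into the N-methyl group.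

**Step 13 (double Mitsunobu).** The most likely failure is elimination of the activated C6 alkoxyphosphonium ion toward C5 instead of substitution next to the C7 methyl, or stalling at the mono-ester. The fallback sets out from 14 and returns at 20. C6 is inverted first with a small, more acidic partner (PPh3, DIAD, 4-nitrobenzoic acid) to give (4S,4aR,6S,7R,7aS)-2,4,7-trimethyloctahydro-1H-cyclopenta[c]pyridin-6-yl 4-nitrobenzoate F7. K2CO3 in MeOH cleaves this to (4S,4aR,6S,7R,7aS)-2,4,7-trimethyloctahydro-1H-cyclopenta[c]pyridin-6-ol F8. Both ester bonds are then formed with retention by Steglich acylation (19, EDC·HCl, DMAP, CH2Cl2).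

## Further compounds

F1 | step 1 | (2S,3R)-2-methyl-3-(nitromethyl)cyclopentan-1-one | O=C1CC[C@@H](C[N+](=O)[O-])[C@@H]1C
F2 | step 1 | (6S,7R)-6-methyl-7-(nitromethyl)-1,4-dioxaspiro[4.4]nonane | C12(OCCO1)CC[C@@H](C[N+](=O)[O-])[C@@H]2C
F3 | step 1 | [(6S,7R)-6-methyl-1,4-dioxaspiro[4.4]nonan-7-yl]methanamine | C12(OCCO1)CC[C@@H](CN)[C@@H]2C
F4 | step 1 | [(6R,7S)-6-methyl-1,4-dioxaspiro[4.4]nonan-7-yl]methanaminium 2-hydroxy-2-phenylacetate (the SMILES omits the configuration of the mandelate) | C12(OCCO1)CC[C@H](C[NH3+])[C@H]2C.OC(C([O-])=O)c1ccccc1
F0 | step 7 | none | none
F5 | step 6 | methyl (2-bromoprop-2-en-1-yl){[(1S,2R)-2-methyl-3-oxo-4-(phenylselanyl)cyclopentyl]methyl}carbamate | O=C1C([Se]c2ccccc2)C[C@H](CN(C(=O)OC)CC(Br)=C)[C@H]1C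
F0 | step 8 | none | none
F6 | step 9 | methyl (4S,4aR,6R,7R,7aS)-6-hydroxy-4,7-dimethyloctahydro-2H-cyclopenta[c]pyridine-2-carboxylate | O[C@@H]1C[C@H]2[C@H](CN(C(=O)OC)C[C@H]2C)[C@H]1C
F7 | step 13 | (4S,4aR,6S,7R,7aS)-2,4,7-trimethyloctahydro-1H-cyclopenta[c]pyridin-6-yl 4-nitrobenzoate | O=C(O[C@H]1C[C@H]2[C@H](CN(C)C[C@H]2C)[C@H]1C)c1ccc(cc1)[N+](=O)[O-]
F8 | step 13 | (4S,4aR,6S,7R,7aS)-2,4,7-trimethyloctahydro-1H-cyclopenta[c]pyridin-6-ol | O[C@H]1C[C@H]2[C@H](CN(C)C[C@H]2C)[C@H]1C
A1 | alternative 1 | (R)-4-[(tert-butyldimethylsilyl)oxy]cyclopent-2-en-1-one | CC(C)(C)[Si](C)(C)O[C@@H]1CC(=O)C=C1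
A2 | alternative 1 | N-benzyl-N-methylmethaniminium trifluoroacetate | C=[N+](C)Cc1ccccc1.[O-]C(=O)C(F)(F)F
A3 | alternative 1 | (2S,3R,4R)-2-{[benzyl(methyl)amino]methyl}-4-[(tert-butyldimethylsilyl)oxy]-3-methylcyclopentan-1-one | CC(C)(C)[Si](C)(C)O[C@@H]1CC(=O)[C@H](CN(C)Cc2ccccc2)[C@H]1C
A4 | alternative 2 | methyl [(2E)-but-2-en-1-yl][(2S)-2-methylbut-3-yn-1-yl]carbamate | C#C[C@H](C)CN(C(=O)OC)C/C=C/C
A5 | alternative 2 | methyl (4S,7R,7aR)-4,7-dimethyl-6-oxo-1,3,4,6,7,7a-hexahydro-2H-cyclopenta[c]pyridine-2-carboxylate | O=C1C=C2[C@H](CN(C(=O)OC)C[C@H]2C)[C@H]1C
A6 | alternative 3 | methyl (3S,4R)-3-methyl-4-{(2Z)-2-[(trimethylsilyl)oxy]but-2-en-1-yl}-3,4-dihydropyridine-1(2H)-carboxylate | C/C=C(\O[Si](C)(C)C)C[C@H]1C=CN(C(=O)OC)C[C@H]1C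
A7 | alternative 3 | methyl (4S,4aR,7R,7aS)-1-methoxy-4,7-dimethyl-6-oxooctahydro-2H-cyclopenta[c]pyridine-2-carboxylate (C1 undefined) | O=C1C[C@H]2[C@H](C(OC)N(C(=O)OC)C[C@H]2C)[C@H]1C
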